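**Plan**

1. Drimane numbering is used: C1 carries the ester, C4 the gem-dimethyl group, C5 and C10 are the ring fusion (C10 quaternary, methyl), C9 carries the C11 formyl group and C8 the C12 formyl group; ring A = C1–C5 and C10, ring B = C5–C10.
2. Enabling feature: ring B is a cyclohexene whose C9 bears a formyl group next to quaternary C10. Read backwards, C11(=O)–C9=C10(Me) is an (E)-enal dienophile and C5=C6–C7=C8 a diene, once the C7=C8 bond is moved to C6=C7; the C12 carbonyl on C8 brings it back by conjugation.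
3. Retrosynthesis: (a) adjust C11 (acetal), C12 (oxidation level) and the double-bond position; (b) cut C5–C10 and C8–C9 together (intramolecular Diels–Alder, the C1–C4 tether becomes ring A) to an acyclic trienal; (c) cut C1–C2 (enantioselective alkylzinc addition to a five-carbon enal), the C1–O acyl bond and C5=C6 (Horner–Wadsworth–Emmons).
4. Forward: the linear C15 chain is joined in eight steps; one cycloaddition closes ring B and, through the tether, ring A; four steps then adjust C11 and C12.
5. Stereochemistry: C1 (R) comes from the catalyst-controlled zinc addition; C5, C9 and C10 come from C1 and the alkene geometries in the cycloaddition; C9 is held as an acetal while the double bond is moved.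

Key step: step 9

Assumption: 2,2-dimethylbut-3-en-1-ol and (E)-4-acetoxy-2-methylbut-2-enal are treated as catalogue compounds; the former is otherwise the γ-adduct of prenylmagnesium chloride with formaldehyde.

**Route**

Step 1
Reactants: 1 2,2-dimethylbut-3-en-1-ol
Product: 2 2,2-dimethylbut-3-enal
Conditions: (COCl)2, DMSO, CH2Cl2, −78 °C; Et3N, −78 to 0 °C; product distilled
Reagents that add atoms: none
Why: Swern oxidation of a primary alcohol; the aldehyde has no α-hydrogen, so neither enolisation nor migration of the vinyl double bond into conjugation is possible.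

Step 2
Reactants: 2 2,2-dimethylbut-3-enal; 3 triethyl 4-phosphonocrotonate
Product: 4 ethyl (2E,4E)-6,6-dimethylocta-2,4,7-trienoate
Conditions: 3, LiN(SiMe3)2, THF, −78 °C; then 2, −78 to 0 °C
Reagents that add atoms: none
Why: Horner–Wadsworth–Emmons olefination: the lithiated phosphonate adds through the carbon next to phosphorus to the hindered, non-enolisable aldehyde and should give the new C5=C6 bond as the (E)-alkene, the second (E)-alkene coming with the reagent.

Step 3
Reactants: 4 ethyl (2E,4E)-6,6-dimethylocta-2,4,7-trienoate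
Product: 5 (2E,4E)-6,6-dimethylocta-2,4,7-trien-1-ol
Conditions: iBu2AlH (2.2 equiv), CH2Cl2, −78 °C; aq. potassium sodium tartrate
Reagents that add atoms: none
Why: Hydride 1,2-reduction of the conjugated ester to the dienylic alcohol; the isolated and conjugated alkenes are inert to iBu2AlH at this temperature.

Step 4
Reactants: 5 (2E,4E)-6,6-dimethylocta-2,4,7-trien-1-ol
Product: 6 tert-butyl{[(2E,4E)-6,6-dimethylocta-2,4,7-trien-1-yl]oxy}diphenylsilane
Conditions: tBuPh2SiCl, imidazole, CH2Cl2, 0 °C to rt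
Reagents that add atoms: tert-butylchlorodiphenylsilane, CC(C)(C)[Si](Cl)(c1ccccc1)c1ccccc1
Why: Imidazole-promoted silylation of the primary alcohol gives an ether that should tolerate boranes, organozinc reagents, mild acid and mild base and is removed later with fluoride.

Step 5
Reactants: 6 tert-butyl{[(2E,4E)-6,6-dimethylocta-2,4,7-trien-1-yl]oxy}diphenylsilane; 7 (2E)-4-acetoxy-2-methylbut-2-enal
Product: 11 (2E,4R,8E,10E)-12-[(tert-butyldiphenylsilyl)oxy]-4-hydroxy-3,7,7-trimethyldodeca-2,8,10-trien-1-yl acetate, via alkyldiethylborane 8 (not isolated), via dialkylzinc 9 (not isolated), via alkyl(trimethylsilylmethyl)zinc 10 (not isolated)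
Conditions: Et2BH (from BH3·SMe2 and Et3B), Et2O, 0 °C to rt; Et2Zn, 0 °C, then volatiles off; Zn(CH2SiMe3)2, Et2O; then 7, Ti(OiPr)4 (1.5 equiv), (1S,2S)-1,2-bis(trifluoromethanesulfonamido)cyclohexane (8 mol %), toluene, −20 °C; aq. NH4Cl
Reagents that add atoms: none
Why: Hydroboration, boron–zinc exchange and titanium bis(sulfonamide)-catalysed enantioselective organozinc addition to an aldehyde: Et2BH should take the monosubstituted vinyl group in preference to the 1,4-disubstituted diene and place boron on the terminal carbon, the mixed zinc reagent transfers only the functionalised alkyl group, the acetate is tolerated, and the (1S,2S) ligand is expected to direct the alkyl group to the Re face of the α-methyl enal and so set C1 as (R).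

Step 6
Reactants: 11 (2E,4R,8E,10E)-12-[(tert-butyldiphenylsilyl)oxy]-4-hydroxy-3,7,7-trimethyldodeca-2,8,10-trien-1-yl acetate; 12 (2E)-3-(4-methoxyphenyl)prop-2-enoyl chloride
Product: 13 (2E,4R,8E,10E)-1-acetoxy-12-[(tert-butyldiphenylsilyl)oxy]-3,7,7-trimethyldodeca-2,8,10-trien-4-yl (2E)-3-(4-methoxyphenyl)prop-2-enoate
Conditions: 12, Et3N, 4-(dimethylamino)pyridine (cat.), CH2Cl2, 0 °C to rt
Reagents that add atoms: none
Why: Acylation of the secondary allylic alcohol by the acid chloride under nucleophilic catalysis installs the ester of the target while the chain is still unhindered; the C1–O bond is not broken, so the configuration is retained.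

Step 7
Reactants: 13 (2E,4R,8E,10E)-1-acetoxy-12-[(tert-butyldiphenylsilyl)oxy]-3,7,7-trimethyldodeca-2,8,10-trien-4-yl (2E)-3-(4-methoxyphenyl)prop-2-enoate
Product: 14 (2E,4R,8E,10E)-12-[(tert-butyldiphenylsilyl)oxy]-1-hydroxy-3,7,7-trimethyldodeca-2,8,10-trien-4-yl (2E)-3-(4-methoxyphenyl)prop-2-enoate
Conditions: K2CO3 (0.2 equiv), MeOH, 0 °C
Reagents that add atoms: none
Why: Base-catalysed transesterification should remove the unhindered primary acetate much faster than the hindered, conjugated and electron-rich secondary cinnamate, and the (E)-alkene keeps the freed hydroxyl away from the C1 ester so that acyl migration cannot occur.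

Step 8
Reactants: 14 (2E,4R,8E,10E)-12-[(tert-butyldiphenylsilyl)oxy]-1-hydroxy-3,7,7-trimethyldodeca-2,8,10-trien-4-yl (2E)-3-(4-methoxyphenyl)prop-2-enoate
Product: 15 (2E,4R,8E,10E)-12-[(tert-butyldiphenylsilyl)oxy]-3,7,7-trimethyl-1-oxododeca-2,8,10-trien-4-yl (2E)-3-(4-methoxyphenyl)prop-2-enoate
Conditions: MnO2 (excess), CH2Cl2, rt
Reagents that add atoms: none
Why: Selective allylic oxidation by MnO2 under neutral conditions gives the (E)-enal without touching the silyl ether, the ester or the alkene geometry.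

Step 9
Reactants: 15 (2E,4R,8E,10E)-12-[(tert-butyldiphenylsilyl)oxy]-3,7,7-trimethyl-1-oxododeca-2,8,10-trien-4-yl (2E)-3-(4-methoxyphenyl)prop-2-enoate
Product: 16 (1R,4aS,7S,8S,8aS)-7-{[(tert-butyldiphenylsilyl)oxy]methyl}-8-formyl-4,4,8a-trimethyl-1,2,3,4,4a,7,8,8a-octahydronaphthalen-1-yl (2E)-3-(4-methoxyphenyl)prop-2-enoate
Conditions: Me2AlCl (2.5 equiv), CH2Cl2, −78 to 0 °C; aq. HCl (1 M), 0 °C
Reagents that add atoms: none
Why: Me2AlCl binds the formyl oxygen of the (E)-enal and lowers its LUMO, and the C9=C10 dienophile then adds suprafacially to the C5=C6–C7=C8 diene in a concerted, asynchronous [4π+2π] cycloaddition that forms C5–C10 and C8–C9 together. The closest known reaction type is the Lewis-acid-promoted type 1 intramolecular Diels–Alder reaction of (E,E,E)-1,7,9-decatrienals to trans-fused octalins, which includes β-methyl enal dienophiles that deliver an angular methyl group. Ring B closes as the six-membered ring of the cycloaddition itself, and ring A closes in the same transition state through the C1–C4 tether, which adopts a chair-like six-membered array (C10, C1, C2, C3, C4, C5) helped by the gem-dimethyl group at C4. C9 and C10 follow from the (E)-enal geometry (methyl and formyl stay cis), C5 follows from the endo position of the aluminium-bound formyl group, which sets H5 trans to the C10 methyl, C8 follows from the (E,E)-diene, and the absolute sense of all four follows from C1, whose acyloxy group sits equatorial on the chair tether with the C1–O bond anti to the forming C5–C10 bond and away from the diene. The step needs endo over exo selectivity, one π-face of the enal and cycloaddition faster than ionisation of the dienylic silyl ether; the Lewis acid at low temperature, the trans relation of formyl group and tether, and the stereoelectronic and steric preference of the allylic ester are meant to secure these.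

Step 10
Reactants: 16 (1R,4aS,7S,8S,8aS)-7-{[(tert-butyldiphenylsilyl)oxy]methyl}-8-formyl-4,4,8a-trimethyl-1,2,3,4,4a,7,8,8a-octahydronaphthalen-1-yl (2E)-3-(4-methoxyphenyl)prop-2-enoate
Product: 17 (1R,4aS,7S,8S,8aS)-7-{[(tert-butyldiphenylsilyl)oxy]methyl}-8-(dimethoxymethyl)-4,4,8a-trimethyl-1,2,3,4,4a,7,8,8a-octahydronaphthalen-1-yl (2E)-3-(4-methoxyphenyl)prop-2-enoate
Conditions: HC(OMe)3, MeOH, pyridinium p-toluenesulfonate (cat.), rt
Reagents that add atoms: methanol, CO; trimethyl orthoformate, COC(OC)OC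
Why: Acid-catalysed acetalisation of the only aldehyde masks C11 and removes the acidity of H9, so the C9 configuration cannot be lost while the ring B double bond is moved; the silyl ether and the ester should tolerate the mild acid.

Step 11
Reactants: 17 (1R,4aS,7S,8S,8aS)-7-{[(tert-butyldiphenylsilyl)oxy]methyl}-8-(dimethoxymethyl)-4,4,8a-trimethyl-1,2,3,4,4a,7,8,8a-octahydronaphthalen-1-yl (2E)-3-(4-methoxyphenyl)prop-2-enoate
Product: 18 (1R,4aS,7S,8S,8aS)-8-(dimethoxymethyl)-7-(hydroxymethyl)-4,4,8a-trimethyl-1,2,3,4,4a,7,8,8a-octahydronaphthalen-1-yl (2E)-3-(4-methoxyphenyl)prop-2-enoate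
Conditions: Bu4NF, AcOH, THF, rt
Reagents that add atoms: none
Why: Fluoride-mediated desilylation, buffered with acetic acid to protect the ester, frees the C12 alcohol; the acetal is stable to these conditions.

Step 12
Reactants: 18 (1R,4aS,7S,8S,8aS)-8-(dimethoxymethyl)-7-(hydroxymethyl)-4,4,8a-trimethyl-1,2,3,4,4a,7,8,8a-octahydronaphthalen-1-yl (2E)-3-(4-methoxyphenyl)prop-2-enoate
Product: 20 (1R,4aS,8R,8aS)-8-(dimethoxymethyl)-7-formyl-4,4,8a-trimethyl-1,2,3,4,4a,5,8,8a-octahydronaphthalen-1-yl (2E)-3-(4-methoxyphenyl)prop-2-enoate, via deconjugated aldehyde 19 (not isolated)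
Conditions: Dess–Martin periodinane, pyridine, CH2Cl2, 0 °C to rt; aqueous wash; then 1,8-diazabicyclo[5.4.0]undec-7-ene (0.2 equiv), CH2Cl2, 0 °C to rt
Reagents that add atoms: none
Why: Dess–Martin oxidation gives the β,γ-unsaturated aldehyde, whose doubly activated H8 is removed by the amidine base, and protonation of the dienolate at C6 should give the conjugated C7=C8 enal as the thermodynamic product (base-mediated alkene conjugation); H9 is not acidic in the acetal, so C9 is untouched.

Step 13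
Reactants: 20 (1R,4aS,8R,8aS)-8-(dimethoxymethyl)-7-formyl-4,4,8a-trimethyl-1,2,3,4,4a,5,8,8a-octahydronaphthalen-1-yl (2E)-3-(4-methoxyphenyl)prop-2-enoate
Product: 21 (1R,4aS,8R,8aS)-7,8-diformyl-4,4,8a-trimethyl-1,2,3,4,4a,5,8,8a-octahydronaphthalen-1-yl (2E)-3-(4-methoxyphenyl)prop-2-enoate
Conditions: pyridinium p-toluenesulfonate (cat.), acetone/H2O (10:1), rt
Reagents that add atoms: water, O
Why: Mild acid-catalysed acetal hydrolysis releases the C11 aldehyde; water should trap the oxocarbenium ion faster than it can lose H9, and the absence of base avoids the base-induced C9 epimerisation to which such ene-dialdehydes are prone.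

**Compound list**

1 | 2,2-dimethylbut-3-en-1-ol | C=CC(C)(C)CO | starting material
2 | 2,2-dimethylbut-3-enal | C=CC(C)(C)C=O | intermediate
3 | triethyl 4-phosphonocrotonate (ethyl (2E)-4-(diethoxyphosphoryl)but-2-enoate) | CCOC(=O)/C=C/CP(=O)(OCC)OCC | starting material
4 | ethyl (2E,4E)-6,6-dimethylocta-2,4,7-trienoate | CCOC(=O)/C=C/C=C/C(C)(C)C=C | intermediate
5 | (2E,4E)-6,6-dimethylocta-2,4,7-trien-1-ol | OC/C=C/C=C/C(C)(C)C=C | intermediate
6 | tert-butyl{[(2E,4E)-6,6-dimethylocta-2,4,7-trien-1-yl]oxy}diphenylsilane | C=CC(C)(C)/C=C/C=C/CO[Si](c1ccccc1)(c1ccccc1)C(C)(C)C | intermediate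
7 | (2E)-4-acetoxy-2-methylbut-2-enal | CC(=O)OC/C=C(\C)C=O | starting material
8 | diethyl{(4E,6E)-8-[(tert-butyldiphenylsilyl)oxy]-3,3-dimethylocta-4,6-dien-1-yl}borane | CCB(CC)CCC(C)(C)/C=C/C=C/CO[Si](c1ccccc1)(c1ccccc1)C(C)(C)C | intermediate
9 | bis{(4E,6E)-8-[(tert-butyldiphenylsilyl)oxy]-3,3-dimethylocta-4,6-dien-1-yl}zinc | C(CC(C)(C)/C=C/C=C/CO[Si](c1ccccc1)(c1ccccc1)C(C)(C)C)[Zn]CCC(C)(C)/C=C/C=C/CO[Si](c1ccccc1)(c1ccccc1)C(C)(C)C | intermediate
10 | {(4E,6E)-8-[(tert-butyldiphenylsilyl)oxy]-3,3-dimethylocta-4,6-dien-1-yl}[(trimethylsilyl)methyl]zinc | C[Si](C)(C)C[Zn]CCC(C)(C)/C=C/C=C/CO[Si](c1ccccc1)(c1ccccc1)C(C)(C)C | intermediate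
11 | (2E,4R,8E,10E)-12-[(tert-butyldiphenylsilyl)oxy]-4-hydroxy-3,7,7-trimethyldodeca-2,8,10-trien-1-yl acetate | CC(=O)OC/C=C(\C)[C@H](O)CCC(C)(C)/C=C/C=C/CO[Si](c1ccccc1)(c1ccccc1)C(C)(C)C | intermediate
12 | (2E)-3-(4-methoxyphenyl)prop-2-enoyl chloride (4-methoxycinnamoyl chloride) | COc1ccc(/C=C/C(Cl)=O)cc1 | starting material
13 | (2E,4R,8E,10E)-1-acetoxy-12-[(tert-butyldiphenylsilyl)oxy]-3,7,7-trimethyldodeca-2,8,10-trien-4-yl (2E)-3-(4-methoxyphenyl)prop-2-enoate | CC(=O)OC/C=C(\C)[C@H](OC(=O)/C=C/c1ccc(OC)cc1)CCC(C)(C)/C=C/C=C/CO[Si](c1ccccc1)(c1ccccc1)C(C)(C)C | intermediate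
14 | (2E,4R,8E,10E)-12-[(tert-butyldiphenylsilyl)oxy]-1-hydroxy-3,7,7-trimethyldodeca-2,8,10-trien-4-yl (2E)-3-(4-methoxyphenyl)prop-2-enoate | OC/C=C(\C)[C@H](OC(=O)/C=C/c1ccc(OC)cc1)CCC(C)(C)/C=C/C=C/CO[Si](c1ccccc1)(c1ccccc1)C(C)(C)C | intermediate
15 | (2E,4R,8E,10E)-12-[(tert-butyldiphenylsilyl)oxy]-3,7,7-trimethyl-1-oxododeca-2,8,10-trien-4-yl (2E)-3-(4-methoxyphenyl)prop-2-enoate | O=C/C=C(\C)[C@H](OC(=O)/C=C/c1ccc(OC)cc1)CCC(C)(C)/C=C/C=C/CO[Si](c1ccccc1)(c1ccccc1)C(C)(C)C | intermediate
16 | (1R,4aS,7S,8S,8aS)-7-{[(tert-butyldiphenylsilyl)oxy]methyl}-8-formyl-4,4,8a-trimethyl-1,2,3,4,4a,7,8,8a-octahydronaphthalen-1-yl (2E)-3-(4-methoxyphenyl)prop-2-enoate | COc1ccc(/C=C/C(=O)O[C@@H]2CCC(C)(C)[C@@H]3C=C[C@H](CO[Si](c4ccccc4)(c4ccccc4)C(C)(C)C)[C@H](C=O)[C@@]23C)cc1 | intermediate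
17 | (1R,4aS,7S,8S,8aS)-7-{[(tert-butyldiphenylsilyl)oxy]methyl}-8-(dimethoxymethyl)-4,4,8a-trimethyl-1,2,3,4,4a,7,8,8a-octahydronaphthalen-1-yl (2E)-3-(4-methoxyphenyl)prop-2-enoate | COc1ccc(/C=C/C(=O)O[C@@H]2CCC(C)(C)[C@@H]3C=C[C@H](CO[Si](c4ccccc4)(c4ccccc4)C(C)(C)C)[C@H](C(OC)OC)[C@@]23C)cc1 | intermediate
18 | (1R,4aS,7S,8S,8aS)-8-(dimethoxymethyl)-7-(hydroxymethyl)-4,4,8a-trimethyl-1,2,3,4,4a,7,8,8a-octahydronaphthalen-1-yl (2E)-3-(4-methoxyphenyl)prop-2-enoate | COc1ccc(/C=C/C(=O)O[C@@H]2CCC(C)(C)[C@@H]3C=C[C@H](CO)[C@H](C(OC)OC)[C@@]23C)cc1 | intermediate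
19 | (1R,4aS,7S,8S,8aS)-8-(dimethoxymethyl)-7-formyl-4,4,8a-trimethyl-1,2,3,4,4a,7,8,8a-octahydronaphthalen-1-yl (2E)-3-(4-methoxyphenyl)prop-2-enoate (C7 configuration as formed; it is lost in the next stage) | COc1ccc(/C=C/C(=O)O[C@@H]2CCC(C)(C)[C@@H]3C=C[C@H](C=O)[C@H](C(OC)OC)[C@@]23C)cc1 | intermediate
20 | (1R,4aS,8R,8aS)-8-(dimethoxymethyl)-7-formyl-4,4,8a-trimethyl-1,2,3,4,4a,5,8,8a-octahydronaphthalen-1-yl (2E)-3-(4-methoxyphenyl)prop-2-enoate | COc1ccc(/C=C/C(=O)O[C@@H]2CCC(C)(C)[C@@H]3CC=C(C=O)[C@H](C(OC)OC)[C@@]23C)cc1 | intermediate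
21 | (1R,4aS,8R,8aS)-7,8-diformyl-4,4,8a-trimethyl-1,2,3,4,4a,5,8,8a-octahydronaphthalen-1-yl (2E)-3-(4-methoxyphenyl)prop-2-enoate | COc1ccc(/C=C/C(=O)O[C@@H]2CCC(C)(C)[C@@H]3CC=C(C=O)[C@H](C=O)[C@@]23C)cc1 | target

**Count and risks**

Total step count: 13. Longest linear sequence: 13 steps (1 to 21); compounds 3, 7 and 12 enter as purchased reagents.

Steps most likely to fail:

1. Step 9. The β,β-disubstituted enal may cyclise too slowly at the temperatures where the aluminium Lewis acid is selective. Exo (cis-fused) closure, addition to the other π-face or ionisation of the dienylic silyl ether could then compete. The fallback replaces the neutral Lewis-acid complex by a cationic dienophile. It sets out from 15, which is acetalised (HC(OMe)3, MeOH, pyridinium p-toluenesulfonate) to the trienal dimethyl acetal F1. Catalytic Me3SiOTf in CH2Cl2 at −78 °C ionises F1 to a 1-methoxyallyl cation, which should undergo the intramolecular ionic Diels–Alder reaction of an unsaturated acetal. Methoxide return from Me3SiOMe then gives the acetal directly, so the fallback comes back to the route at 17.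

2. Step 13. Configuration at C9 may be lost during hydrolysis, either by proton loss from the oxocarbenium ion or by acid-catalysed enolisation of the freed aldehyde, because H9 is both allylic and α to the formyl group. The fallback avoids a free C11 aldehyde until the last operation. It sets out from 20: Luche reduction (NaBH4, CeCl3·7H2O, MeOH, −40 °C) gives the allylic alcohol F2. Aqueous acetic acid in THF opens the acetal with immediate capture by the C12 hydroxyl, giving the lactol F3. NaBH4 in MeOH reduces F3 through its open form to the 11,12-diol F4. Swern oxidation, with both hydroxyls activated at −78 °C before Et3N is added, converts F4 to the dialdehyde, so the fallback comes back at 21.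

3. Step 5. Et2BH may also hydroborate the diene, or the boron-to-zinc exchange may be incomplete, so that ethyl rather than the functionalised alkyl group is transferred. The fallback makes the zinc reagent from an isolated halide. It sets out from 6: hydroboration with 9-borabicyclo[3.3.1]nonane and oxidation with NaBO3·4H2O give the primary alcohol F5. PPh3, I2 and imidazole convert F5 to the iodide F6. Iodine–zinc exchange of F6 with Et2Zn (CuI cat.) delivers the dialkylzinc, so the fallback comes back at 9 and continues through 10 to 11 as in step 5.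

**Further compounds**

F1 | step 9 | (2E,4R,8E,10E)-12-[(tert-butyldiphenylsilyl)oxy]-1,1-dimethoxy-3,7,7-trimethyldodeca-2,8,10-trien-4-yl (2E)-3-(4-methoxyphenyl)prop-2-enoate | COC(OC)/C=C(\C)[C@H](OC(=O)/C=C/c1ccc(OC)cc1)CCC(C)(C)/C=C/C=C/CO[Si](c1ccccc1)(c1ccccc1)C(C)(C)C
F2 | step 13 | (1R,4aS,8S,8aS)-8-(dimethoxymethyl)-7-(hydroxymethyl)-4,4,8a-trimethyl-1,2,3,4,4a,5,8,8a-octahydronaphthalen-1-yl (2E)-3-(4-methoxyphenyl)prop-2-enoate | COc1ccc(/C=C/C(=O)O[C@@H]2CCC(C)(C)[C@@H]3CC=C(CO)[C@H](C(OC)OC)[C@@]23C)cc1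
F3 | step 13 | (5aS,9R,9aS,9bS)-1-hydroxy-6,6,9a-trimethyl-1,3,5,5a,6,7,8,9,9a,9b-decahydronaphtho[1,2-c]furan-9-yl (2E)-3-(4-methoxyphenyl)prop-2-enoate (both C1 anomers) | COc1ccc(/C=C/C(=O)O[C@@H]2CCC(C)(C)[C@@H]3CC=C4COC(O)[C@@H]4[C@@]23C)cc1
F4 | step 13 | (1R,4aS,8S,8aS)-7,8-bis(hydroxymethyl)-4,4,8a-trimethyl-1,2,3,4,4a,5,8,8a-octahydronaphthalen-1-yl (2E)-3-(4-methoxyphenyl)prop-2-enoate | COc1ccc(/C=C/C(=O)O[C@@H]2CCC(C)(C)[C@@H]3CC=C(CO)[C@H](CO)[C@@]23C)cc1
F5 | step 5 | (4E,6E)-8-[(tert-butyldiphenylsilyl)oxy]-3,3-dimethylocta-4,6-dien-1-ol | OCCC(C)(C)/C=C/C=C/CO[Si](c1ccccc1)(c1ccccc1)C(C)(C)C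
F6 | step 5 | tert-butyl{[(2E,4E)-8-iodo-6,6-dimethylocta-2,4-dien-1-yl]oxy}diphenylsilane | ICCC(C)(C)/C=C/C=C/CO[Si](c1ccccc1)(c1ccccc1)C(C)(C)C
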